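**Retrosynthetic overview**

1. Structural feature: ring A (the dearomatised acylphloroglucinol ring, with one unsubstituted carbon, here called its free carbon, and one C(Me)(prenyl) carbon, here called its quaternary carbon) and ring B (the cyclopentane; C2' = CH carrying the link, C3' = carbinol carbon, C6' = CH carrying isopropenyl) are joined by one CH2 (C1'). C1' lies between the free carbon of ring A, which is the central carbon of a cyclic β-diketone, and C2', which is a ketone α-carbon once the C3' methyl is removed, so C1' is a formaldehyde carbon.
2. Last disconnection: C3'–CH3, by methyl addition to the ring B ketone 18.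
3. Key disconnection: the two bonds of C1', to the free carbon of ring A and to C2', together, from trione 8, formaldehyde 15 and silyl enol ether 14, through o-quinone methide 16, an inverse-demand hetero-Diels–Alder reaction and hydrolysis of silyl ketal 17.
4. Fragments: 8 from 2-methylphloroglucinol (acylation, bromine block at the free carbon, Pd-catalysed asymmetric dearomative prenylation setting the quaternary carbon, debromination); 14 from cyclopent-2-en-1-one (Cu-catalysed asymmetric isopropenyl conjugate addition setting C6', O-silylation of the enolate).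
5. Ring order: no carbocycle is built; ring A comes from the arene and is dearomatised in step 4, ring B comes from cyclopentenone, and the only ring closed (the pyran ketal of step 7) is opened again.

Key step: step 7

Remark on the chemistry: ring A compounds are β,β'-triketones written as the single enol tautomer shown in the SMILES; CIP labels at the quaternary carbon of ring A refer to that tautomer.
Remark on the chemistry: the sense of induction of the chiral ligands in steps 4 and 6 is assumed to invert with the ligand enantiomer; the enantiomer of each is chosen to give R at the quaternary carbon of ring A and R at C6', to be confirmed by correlation.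
Remark on the chemistry: any minor enantiomer carried by 8 or 14 becomes a diastereomer of 18 in step 7 and is to be removed there by chromatography.

**Step 1**
Reactants: 1 2-methylphloroglucinol; 2 isobutyryl chloride
Product: 3 1-(2,4,6-trihydroxy-3-methylphenyl)-2-methylpropan-1-one
Conditions: AlCl3 (4 equiv), PhNO2/CH2Cl2, 0 → 50 °C; aq. HCl work-up
Reagents that add atoms: none
Why: Friedel–Crafts C-acylation of the strongly activated triol at one of its two equivalent free ring positions should stop at the ketone because the first acyl group deactivates the ring.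

**Step 2**
Reactants: 3 1-(2,4,6-trihydroxy-3-methylphenyl)-2-methylpropan-1-one
Product: 4 1-(3-bromo-2,4,6-trihydroxy-5-methylphenyl)-2-methylpropan-1-one
Conditions: NBS (1.0 equiv), THF, −40 → 0 °C
Reagents that add atoms: N-bromosuccinimide, O=C1CCC(=O)N1Br
Why: Electrophilic aromatic bromination should take the only remaining unsubstituted ring carbon (the free carbon of ring A, which later takes C1'), blocking it for the dearomatising step, while one equivalent at low temperature limits ipso attack.

**Step 3**
Reactants: 5 prenol (3-methylbut-2-en-1-ol)
Product: 6 tert-butyl 3-methylbut-2-en-1-yl carbonate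
Conditions: Boc2O (1.2 equiv), DMAP (5 mol%), CH2Cl2, rt
Reagents that add atoms: di-tert-butyl dicarbonate, CC(C)(C)OC(=O)OC(=O)OC(C)(C)C
Why: DMAP-catalysed acyl transfer to the primary alcohol should give the mixed carbonate, an ionisable prenyl donor that releases its own base on ionisation.

**Step 4**
Reactants: 4 1-(3-bromo-2,4,6-trihydroxy-5-methylphenyl)-2-methylpropan-1-one; 6 tert-butyl 3-methylbut-2-en-1-yl carbonate
Product: 7 (6R)-4-bromo-3,5-dihydroxy-6-methyl-6-(3-methylbut-2-en-1-yl)-2-(2-methylpropanoyl)cyclohexa-2,4-dien-1-one
Conditions: Pd2(dba)3·CHCl3 (2.5 mol%), trans-N,N'-(cyclohexane-1,2-diyl)bis[2-(diphenylphosphanyl)benzamide] (7.5 mol%, single enantiomer as required for (6R)-7), 6 (1.1 equiv), 1,4-dioxane, 10 °C → rt; aq. citric acid work-up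
Reagents that add atoms: none
Why: In this Tsuji–Trost-type asymmetric allylic alkylation with dearomatisation, zerovalent palladium ionises 6 to a 1,1-dimethyl-π-allyl complex and tert-butoxide, and the resulting phenolate should attack the unsubstituted allyl terminus through its methyl-bearing carbon (the brominated carbon is less nucleophilic, the acylated one inert, O-prenyl ethers re-ionise, and the electron-rich anion resists oxidative addition at C–Br), the chiral diphosphine pocket choosing the arene face so that the quaternary carbon of ring A is set as R.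

**Step 5**
Reactants: 7 (6R)-4-bromo-3,5-dihydroxy-6-methyl-6-(3-methylbut-2-en-1-yl)-2-(2-methylpropanoyl)cyclohexa-2,4-dien-1-one
Product: 8 (6R)-3,5-dihydroxy-6-methyl-6-(3-methylbut-2-en-1-yl)-2-(2-methylpropanoyl)cyclohexa-2,4-dien-1-one (ring A trione, enol form)
Conditions: Na2SO3 (2 equiv), THF/H2O, 0 °C → rt; then aq. citric acid
Reagents that add atoms: none
Why: Reductive dehalogenation by halophilic attack of sulfite on the positive bromine of the 2-bromo-1,3-diketone enol should restore the C–H at the free carbon of ring A without touching the alkenes, the acyl group or the all-carbon quaternary centre.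

**Step 6**
Reactants: 9 2-bromopropene; 10 cyclopent-2-en-1-one
Product: 14 (R)-tert-butyldimethyl{[3-(prop-1-en-2-yl)cyclopent-1-en-1-yl]oxy}silane, via isopropenyllithium 11 (not isolated), via dimethyl(isopropenyl)aluminium 12 (not isolated), via aluminium enolate 13 (not isolated)
Conditions: Li, Et2O, 0 °C; Me2AlCl, −30 °C; Cu(OTf)2 (5 mol%), binaphthol-derived phosphoramidite of bis(1-phenylethyl)amine (10 mol%, diastereomer with the binaphthol axis opposite in CIP label to both amine stereocentres, of the enantiomeric series that gives (R)-14), 10, Et2O, −30 °C; TBSOTf, −30 → 0 °C; filtration through basic alumina, distillation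
Reagents that add atoms: tert-butyldimethylsilyl trifluoromethanesulfonate, CC(C)(C)[Si](C)(C)OS(=O)(=O)C(F)(F)F; dimethylaluminium chloride, C[Al](C)Cl (atoms kept only in 12 and 13); lithium, [Li] (kept only in 11)
Why: In this copper-catalysed asymmetric conjugate addition of an alkenylalane (made by lithiation of 9 and Li-to-Al exchange), the phosphoramidite–copper complex should transfer the isopropenyl group selectively to one enantiotopic face of the enone, setting C6' as R, and O-silylation of the aluminium enolate fixes the enol ether double bond at C2'=C3'.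

**Step 7**
Reactants: 8 (6R)-3,5-dihydroxy-6-methyl-6-(3-methylbut-2-en-1-yl)-2-(2-methylpropanoyl)cyclohexa-2,4-dien-1-one; 15 formaldehyde (as paraformaldehyde); 14 (R)-tert-butyldimethyl{[3-(prop-1-en-2-yl)cyclopent-1-en-1-yl]oxy}silane
Product: 18 (6R)-3,5-dihydroxy-6-methyl-6-(3-methylbut-2-en-1-yl)-2-(2-methylpropanoyl)-4-{[(1S,5R)-2-oxo-5-(prop-1-en-2-yl)cyclopentyl]methyl}cyclohexa-2,4-dien-1-one, via o-quinone methide 16 (not isolated), via silyl ketal cycloadduct 17 (not isolated)
Conditions: 15 (1.5 equiv, in portions), 14 (3 equiv), ethylenediammonium diacetate (10 mol%), 4 Å MS, MeCN, 40 °C; then 0.5 M HCl, THF, 0 °C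
Reagents that add atoms: none
Why: Amine-salt-catalysed Knoevenagel condensation of formaldehyde at the free carbon of ring A, the only enolisable C–H of 8 flanked by two carbonyls, and loss of water give o-quinone methide 16, a strongly electrophilic 1-oxadiene, which the electron-rich C2'=C3' bond of 14 should intercept in an inverse-electron-demand hetero-Diels–Alder reaction (asynchronous, C1'–C2' bonding ahead of O–C3'), so that both bonds of C1' form in one flask. The closest known reaction type is the domino Knoevenagel/hetero-Diels–Alder reaction of cyclic 1,3-diones, aldehydes and enol ethers, and formaldehyde-derived quinone methides of dearomatised acylphloroglucinols are known to add to alkenes. The only ring closed is the transient six-membered O,O-silyl ketal (dihydropyran of 17, closed by the [4+2] cycloaddition through the ring A oxygen on the side of the quaternary carbon and cis-fused to ring B); acid hydrolysis opens it again, so no ring remains, and closure through the other flanking oxygen, on the acyl side, would converge on the same ketone. The one lasting new stereocentre, C2', is controlled by C6': the diene should add to the enol ether face opposite the adjacent isopropenyl group, giving the trans C2'/C6' ketone, which is also the more stable epimer should the α-centre equilibrate. The step needs regioselectivity between the two ketone α-carbons, secured by the regiodefined enol ether of step 6, and chemoselectivity for cross-coupling over methylene-bridged dimerisation of 8, secured by portionwise formaldehyde release, a threefold excess of 14 and the reversibility (retro-Michael) of dimer formation on warming.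

**Step 8**
Reactants: 18 (6R)-3,5-dihydroxy-6-methyl-6-(3-methylbut-2-en-1-yl)-2-(2-methylpropanoyl)-4-{[(1S,5R)-2-oxo-5-(prop-1-en-2-yl)cyclopentyl]methyl}cyclohexa-2,4-dien-1-one
Product: 19 (6R)-3,5-dihydroxy-4-{[(1S,2R,5R)-2-hydroxy-2-methyl-5-(prop-1-en-2-yl)cyclopentyl]methyl}-6-methyl-6-(3-methylbut-2-en-1-yl)-2-(2-methylpropanoyl)cyclohexa-2,4-dien-1-one (CNP0261875.1)
Conditions: CeCl3 (anhydrous, 6 equiv), MeMgBr (6 equiv), THF, −78 → −20 °C; then 0.5 M HCl, 0 °C
Reagents that add atoms: methylmagnesium bromide, C[Mg]Br
Why: In this cerium-mediated Grignard 1,2-addition the first two equivalents turn ring A into its dianion, which shields its carbonyls, and the weakly basic methyl reagent should then add to the ring B ketone from the face anti to the bulky C1' substituent on the neighbouring C2', setting C3' as R with the hydroxyl cis to C1'.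

**Compound list**

1 | 2-methylphloroglucinol (2-methylbenzene-1,3,5-triol) | Cc1c(O)cc(O)cc1O | starting material
2 | isobutyryl chloride | CC(C)C(Cl)=O | starting material
3 | 1-(2,4,6-trihydroxy-3-methylphenyl)-2-methylpropan-1-one | CC(C)C(=O)c1c(O)cc(O)c(C)c1O | intermediate
4 | 1-(3-bromo-2,4,6-trihydroxy-5-methylphenyl)-2-methylpropan-1-one | CC(C)C(=O)c1c(O)c(Br)c(O)c(C)c1O | intermediate
5 | prenol (3-methylbut-2-en-1-ol) | CC(C)=CCO | starting material
6 | tert-butyl 3-methylbut-2-en-1-yl carbonate | CC(C)=CCOC(=O)OC(C)(C)C | intermediate
7 | (6R)-4-bromo-3,5-dihydroxy-6-methyl-6-(3-methylbut-2-en-1-yl)-2-(2-methylpropanoyl)cyclohexa-2,4-dien-1-one | BrC1=C(O)[C@@](C)(CC=C(C)C)C(=O)C(C(=O)C(C)C)=C1O | intermediate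
8 | (6R)-3,5-dihydroxy-6-methyl-6-(3-methylbut-2-en-1-yl)-2-(2-methylpropanoyl)cyclohexa-2,4-dien-1-one (ring A trione, enol form) | C1=C(O)[C@@](C)(CC=C(C)C)C(=O)C(C(=O)C(C)C)=C1O | intermediate
9 | 2-bromopropene | C=C(C)Br | starting material
10 | cyclopent-2-en-1-one | O=C1C=CCC1 | starting material
11 | isopropenyllithium (prop-1-en-2-yllithium) | [Li]C(C)=C | intermediate
12 | dimethyl(prop-1-en-2-yl)aluminium | C=C(C)[Al](C)C | intermediate
13 | dimethylaluminium (R)-3-(prop-1-en-2-yl)cyclopent-1-en-1-olate | C=C(C)[C@@H]1CCC(O[Al](C)C)=C1 | intermediate
14 | (R)-tert-butyldimethyl{[3-(prop-1-en-2-yl)cyclopent-1-en-1-yl]oxy}silane | C=C(C)[C@@H]1CCC(O[Si](C)(C)C(C)(C)C)=C1 | intermediate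
15 | formaldehyde (used as paraformaldehyde) | C=O | starting material
16 | o-quinone methide: (6R)-3-hydroxy-6-methyl-6-(3-methylbut-2-en-1-yl)-4-methylidene-2-(2-methylpropanoyl)cyclohex-2-ene-1,5-dione | C=C1C(=O)[C@@](C)(CC=C(C)C)C(=O)C(C(=O)C(C)C)=C1O | intermediate
17 | silyl ketal cycloadduct: dihydropyran whose ring oxygen sits on the ring A carbon between the former free carbon and the quaternary carbon, with C1' linking the former free carbon of ring A to C2', cis-fused to ring B at C2'–C3' (ring oxygen and C1' on the same face), OTBS on C3', isopropenyl on C6' trans to C1', quaternary carbon of ring A R | C=C(C)[C@@H]1CC[C@@]2(O[Si](C)(C)C(C)(C)C)OC3=C(C[C@@H]12)C(O)=C(C(=O)C(C)C)C(=O)[C@]3(C)CC=C(C)C | intermediate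
18 | (6R)-3,5-dihydroxy-6-methyl-6-(3-methylbut-2-en-1-yl)-2-(2-methylpropanoyl)-4-{[(1S,5R)-2-oxo-5-(prop-1-en-2-yl)cyclopentyl]methyl}cyclohexa-2,4-dien-1-one | C=C(C)[C@@H]1CCC(=O)[C@H]1CC1=C(O)[C@@](C)(CC=C(C)C)C(=O)C(C(=O)C(C)C)=C1O | intermediate
19 | (6R)-3,5-dihydroxy-4-{[(1S,2R,5R)-2-hydroxy-2-methyl-5-(prop-1-en-2-yl)cyclopentyl]methyl}-6-methyl-6-(3-methylbut-2-en-1-yl)-2-(2-methylpropanoyl)cyclohexa-2,4-dien-1-one | C=C(C)[C@@H]1CC[C@@](C)(O)[C@H]1CC1=C(O)[C@@](C)(CC=C(C)C)C(=O)C(C(=O)C(C)C)=C1O | target

**Step count**

Total step count: 8.
Longest linear sequence: 6 steps (steps 1, 2, 4, 5, 7, 8, from 2-methylphloroglucinol).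

**Steps most likely to fail**

Step 7. Michael addition of a second molecule of 8 to the o-quinone methide (methylene-bridged dimerisation) and protodesilylation of the enol ether by the acidic trione and the water released may outrun the cycloaddition. The fallback sets out from 8 and comes back at 18. 8 is aminomethylated at the free carbon of ring A with dimethylmethylideneammonium iodide (CH2Cl2, rt), a Mannich reaction that forms the bond from that carbon to C1' without free formaldehyde, to give the Mannich base (6R)-4-[(dimethylamino)methyl]-3,5-dihydroxy-6-methyl-6-(3-methylbut-2-en-1-yl)-2-(2-methylpropanoyl)cyclohexa-2,4-dien-1-one F1. After removal of unreacted 8, F1 is heated with 14 (toluene, 80 °C). Thermal loss of dimethylamine should release 16 slowly with no free 8 present, 16 is trapped as 17, and the same acid hydrolysis gives 18.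

Step 4. The ambident phenolate may react at oxygen or at the wrong ring carbon, the chiral palladium complex may discriminate the arene faces poorly, the product may re-ionise, or bromine may be lost to zerovalent palladium. The fallback sets out from 4 and comes back at 8. 4 is alkylated with prenyl bromide and NaOMe in MeOH at 0 °C (base-mediated dearomative C-alkylation in a protic medium) to the racemic bromo trione F2. Sulfite debromination as in step 5 gives the racemic ring A trione F3. Its enantiomers are separated by preparative chromatography on a chiral stationary phase; the S enantiomer F4 is set aside and the R enantiomer is 8.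

Step 8. Methyl delivery may show poor facial selectivity, or the basic reagent may enolise the ring B ketone instead of adding to it. The fallback sets out from 18 and comes back at 19. Corey–Chaykovsky epoxidation (trimethylsulfonium iodide, KN(SiMe3)2 in excess so that ring A is first deprotonated, THF, −20 → 0 °C) should add the ylide irreversibly from the face anti to C1' and close to the spiro-epoxide F5, with the oxirane oxygen on C3' cis to C1'; F5 can be purified at this stage. LiEt3BH (excess, THF, 0 °C) then opens the oxirane at its CH2 carbon, which becomes the C3' methyl, giving 19.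

**Further compounds**

F1 | step 7 | Mannich base, (6R)-4-[(dimethylamino)methyl]-3,5-dihydroxy-6-methyl-6-(3-methylbut-2-en-1-yl)-2-(2-methylpropanoyl)cyclohexa-2,4-dien-1-one | CN(C)CC1=C(O)[C@@](C)(CC=C(C)C)C(=O)C(C(=O)C(C)C)=C1O
F2 | step 4 | racemic bromo trione, rac-4-bromo-3,5-dihydroxy-6-methyl-6-(3-methylbut-2-en-1-yl)-2-(2-methylpropanoyl)cyclohexa-2,4-dien-1-one | BrC1=C(O)C(C)(CC=C(C)C)C(=O)C(C(=O)C(C)C)=C1O
F3 | step 4 | racemic ring A trione, rac-3,5-dihydroxy-6-methyl-6-(3-methylbut-2-en-1-yl)-2-(2-methylpropanoyl)cyclohexa-2,4-dien-1-one | C1=C(O)C(C)(CC=C(C)C)C(=O)C(C(=O)C(C)C)=C1O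
F4 | step 4 | (6S)-3,5-dihydroxy-6-methyl-6-(3-methylbut-2-en-1-yl)-2-(2-methylpropanoyl)cyclohexa-2,4-dien-1-one (enantiomer of 8) | C1=C(O)[C@](C)(CC=C(C)C)C(=O)C(C(=O)C(C)C)=C1O
F5 | step 8 | spiro-epoxide of 18 at C3' (oxirane oxygen cis to C1', oxirane CH2 trans to C1') | C=C(C)[C@@H]1CC[C@]2(CO2)[C@H]1CC1=C(O)[C@@](C)(CC=C(C)C)C(=O)C(C(=O)C(C)C)=C1O
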